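## Retrosynthetic overview

- **Feature:** ring A of the benzofuran carries one oxygen only, at C6. C6 is joined through C7 to furan carbon C7a, and the C4=C5 unit hangs on the neighbouring furan carbon C3a. Ring A is therefore a folded (3-vinylfuran-2-yl)acetic acid, with C6 as the carboxyl carbon, C7 as its CH2 and C4/C5 as the vinyl group.
- **Last skeletal bond, C5–C6:** acid 15 → furylketene 17 → 6π ring closure → acetate 20. Removal of the acetate and the MOM groups then gives 21.
- **Furan:** Paal–Knorr closure of tricarbonyl 9, made from α-bromo ketone 7 and diethyl 3-oxopentanedioate 8. The crowded C2–C1' bond is the aryl–acyl bond of flopropione, so no biaryl coupling is needed.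
- **Ester differentiation:** hydride cannot tell the two esters of furan 10 apart, because the conjugated one on C3a is the less reactive. Both are reduced, MnO2 picks out the furylic alcohol (→ CHO → vinyl), and the 2-hydroxyethyl arm is raised to the acid last.
- **Ring order:** ring B (bought, decorated in steps 1–3) → furan (step 6) → ring A (step 11).

Key step: step 11

Remark: Ar stands for 2-methoxy-4,6-bis(methoxymethoxy)-3-(3-methylbut-2-enyl)phenyl, and benzofuran numbering (O1, C2, C3, C3a, C4–C7, C7a) is also used for atoms of rings still to be formed. The target has no stereocentre, and the sp3 centres of 7 (racemic) and 9 (diastereomer mixture) vanish in step 6.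

## Route

Step 1
Reactants: 1 flopropione, 1-(2,4,6-trihydroxyphenyl)propan-1-one; 2 prenyl bromide, 1-bromo-3-methylbut-2-ene
Product: 3 1-[2,4,6-trihydroxy-3-(3-methylbut-2-enyl)phenyl]propan-1-one
Conditions: KOH, H2O, 0 °C to rt (2 as the limiting component)
Reagents that add atoms: none
Why: Base-mediated C-allylation of an acylphloroglucinol: in water the hydrogen-bonded phenoxide of 1 reacts through carbon, the two free ring positions are equivalent, and keeping 2 limiting holds back a second prenylation.

Step 2
Reactants: 3 1-[2,4,6-trihydroxy-3-(3-methylbut-2-enyl)phenyl]propan-1-one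
Product: 4 1-[2-hydroxy-4,6-bis(methoxymethoxy)-3-(3-methylbut-2-enyl)phenyl]propan-1-one
Conditions: MOMCl (2.2 equiv), i-Pr2NEt, CH2Cl2, 0 °C to rt
Reagents that add atoms: chloromethyl methyl ether COCCl
Why: Williamson-type acetal ether formation: the unchelated 4-OH para to the acyl group reacts first, and of the two ortho hydroxyls the open 6-OH is etherified while the 2-OH, wedged between the acyl and prenyl groups, keeps its hydrogen bond to the carbonyl and stays free.

Step 3
Reactants: 4 1-[2-hydroxy-4,6-bis(methoxymethoxy)-3-(3-methylbut-2-enyl)phenyl]propan-1-one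
Product: 5 1-Ar-propan-1-one, 1-[2-methoxy-4,6-bis(methoxymethoxy)-3-(3-methylbut-2-enyl)phenyl]propan-1-one
Conditions: MeI, K2CO3, DMF, rt to 40 °C
Reagents that add atoms: iodomethane CI
Why: Williamson ether synthesis on the only remaining phenol, whose chelation is broken by carbonate in a dipolar aprotic solvent, under conditions too weakly basic to enolise the ketone.

Step 4
Reactants: 5 1-Ar-propan-1-one
Product: 7 2-bromo-1-Ar-propan-1-one (racemic), via silyl enol ether 6 (not isolated)
Conditions: LiN(SiMe3)2, Me3SiCl, THF, −78 °C to 0 °C; volatiles removed; NBS (1.0 equiv), THF, −78 °C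
Reagents that add atoms: N-bromosuccinimide O=C1CCC(=O)N1Br; chlorotrimethylsilane C[Si](C)(C)Cl (its atoms stay in 6 only)
Why: Kinetic deprotonation with in situ silylation, then electrophilic bromination of the silyl enol ether, which at −78 °C is far more nucleophilic than the prenyl alkene or ring-B C5'–H and releases no HBr, so the acetals hold; the new stereocentre is racemic and is erased in step 6.

Step 5
Reactants: 7 2-bromo-1-Ar-propan-1-one; 8 diethyl 3-oxopentanedioate
Product: 9 diethyl 2-(1-Ar-1-oxopropan-2-yl)-3-oxopentanedioate (diastereomer mixture)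
Conditions: 8 (1.5 equiv), NaH (1.4 equiv), THF, 0 °C; then 7, NaI (cat.), rt to 50 °C
Reagents that add atoms: none
Why: SN2 alkylation of a stabilised β-keto ester anion by an α-bromo ketone (acetoacetic ester type synthesis of a 1,4-diketone): the di-ortho-substituted aryl carbonyl is too shielded for the Feist–Benary aldol mode, so the C–C bond forms at the C–Br carbon, and the two new stereocentres need no control because both become sp2 in step 6.

Step 6
Reactants: 9 diethyl 2-(1-Ar-1-oxopropan-2-yl)-3-oxopentanedioate
Product: 10 ethyl 5-Ar-2-(2-ethoxy-2-oxoethyl)-4-methylfuran-3-carboxylate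
Conditions: PPTS (cat.), 4 Å MS, toluene, 100 °C
Reagents that add atoms: none
Why: Paal–Knorr furan synthesis: the enol oxygen of one ketone adds to the other carbonyl and loss of water aromatises, placing the ester-bearing carbon at furan C3 and the CH2CO2Et arm at C2, while a weak acid in a dried aprotic medium gives the MOM acetals no partner for exchange.

Step 7
Reactants: 10 ethyl 5-Ar-2-(2-ethoxy-2-oxoethyl)-4-methylfuran-3-carboxylate
Product: 11 2-[5-Ar-3-(hydroxymethyl)-4-methylfuran-2-yl]ethanol
Conditions: LiAlH4, THF, 0 °C to rt; aq. potassium sodium tartrate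
Reagents that add atoms: none
Why: Exhaustive LiAlH4 reduction of both esters, as practised on homophthalate diesters; ethers, acetals, the furan and the isolated alkene are inert to hydride.

Step 8
Reactants: 11 2-[5-Ar-3-(hydroxymethyl)-4-methylfuran-2-yl]ethanol
Product: 12 5-Ar-2-(2-hydroxyethyl)-4-methylfuran-3-carbaldehyde
Conditions: activated MnO2 (excess), CH2Cl2, rt, stopped at full conversion of 11
Reagents that add atoms: none
Why: Chemoselective MnO2 oxidation of the furylic (benzylic-type) alcohol beside a saturated primary alcohol; the aldehyde is a vinylogous formate (O1–C7a=C3a–CHO) and thus a poor electrophile with little tendency to close to a lactol and be oxidised further.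

Step 9
Reactants: 12 5-Ar-2-(2-hydroxyethyl)-4-methylfuran-3-carbaldehyde
Product: 13 2-(5-Ar-4-methyl-3-vinylfuran-2-yl)ethanol
Conditions: MePPh3Br, KOt-Bu (2.5 equiv each), THF, 0 °C to rt
Reagents that add atoms: methyltriphenylphosphonium bromide C[P+](c1ccccc1)(c1ccccc1)c1ccccc1.[Br-]
Why: Wittig methylenation with the unstabilised ylide, used in excess because the free hydroxyl takes up one equivalent of base; no ester-flanked acidic CH2 is present at this stage to quench the ylide.

Step 10
Reactants: 13 2-(5-Ar-4-methyl-3-vinylfuran-2-yl)ethanol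
Product: 15 2-(5-Ar-4-methyl-3-vinylfuran-2-yl)acetic acid, via aldehyde 14 (not isolated)
Conditions: TEMPO (cat.), PhI(OAc)2 (2.2 equiv), MeCN–H2O (1:1), rt
Reagents that add atoms: water O
Why: Oxoammonium-catalysed oxidation (TEMPO/PhI(OAc)2) of a primary alcohol through aldehyde 14 to the carboxylic acid in aqueous acetonitrile, conditions that tolerate terminal and trisubstituted alkenes, furans and acetals.

Step 11
Reactants: 15 2-(5-Ar-4-methyl-3-vinylfuran-2-yl)acetic acid
Product: 20 2-Ar-3-methyl-1-benzofuran-6-yl acetate (6-O-acetyl-4',6'-bis-O-methoxymethyl glycybenzofuran), via mixed anhydride 16 (not isolated), via furylketene 17 (not isolated), via dienone 18 (not isolated), via phenol 19 (not isolated)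
Conditions: Ac2O, anhydrous NaOAc, BHT (trace), N2, reflux (ca. 140 °C)
Reagents that add atoms: acetic anhydride CC(=O)OC(C)=O
Why: Ac2O turns acid 15 into mixed anhydride 16, and acetate removes the acidified C7–H with loss of acetate (E1cB) to give furylketene 17, in which the ketene C7=C6, furan C7a=C3a and vinyl C4=C5 bonds make up a hexatriene whose central alkene is locked cis by the furan. A thermal, disrotatory 6π-electrocyclization then bonds the ketene carbon C6 to the vinyl terminus C5 and closes the six-membered carbocycle (ring A) as dienone 18, at the cost of the small furan resonance energy only. Proton loss from C5 gives phenol 19, which regains the furan sextet and gains a benzene ring, and Ac2O traps it as acetate 20, so the sequence is pulled forward irreversibly. The closest known reaction type is the Ac2O/NaOAc benzannulation of 3,5-dienoic acids (the ring closure of Stobbe half-acids, also run on furan and thiophene substrates) together with the dienylketene closure of the Danheiser benzannulation. No stereocentre is formed, and regiochemistry is fixed because C6 can reach no carbon other than C5, so only the 6-oxygenated benzofuran can arise. The selectivity needed is ring closure ahead of intermolecular ketene capture (C-acetylation with decarboxylation of the Dakin–West kind, dimerisation), which the enforced proximity of C5 and C6 and moderate dilution secure, while the acetate buffer keeps strong acid out so that the two MOM acetals and the prenyl alkene are left alone.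

Step 12
Reactants: 20 2-Ar-3-methyl-1-benzofuran-6-yl acetate
Product: 19 2-Ar-3-methyl-1-benzofuran-6-ol
Conditions: K2CO3 (cat.), MeOH, rt
Reagents that add atoms: none
Why: Base-catalysed transesterification (Zemplén-type methanolysis) of the aryl acetate, which leaves the acetals, the methyl ether and the alkene untouched and delivers as an isolated compound the phenol that passed through step 11.

Step 13
Reactants: 19 2-Ar-3-methyl-1-benzofuran-6-ol
Product: 21 glycybenzofuran
Conditions: HCl (aq., cat.), MeOH, rt to 40 °C
Reagents that add atoms: none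
Why: Acid-catalysed acetal exchange of the two aryl MOM ethers with methanol, run dilute and near room temperature as for other ortho-prenylphenols so that the freed 4'-OH does not add to the prenyl alkene.

## Compound list

1 | flopropione, 1-(2,4,6-trihydroxyphenyl)propan-1-one | CCC(=O)c1c(O)cc(O)cc1O | starting material
2 | prenyl bromide, 1-bromo-3-methylbut-2-ene | CC(C)=CCBr | starting material
3 | 1-[2,4,6-trihydroxy-3-(3-methylbut-2-enyl)phenyl]propan-1-one | CCC(=O)c1c(O)cc(O)c(CC=C(C)C)c1O | intermediate
4 | 1-[2-hydroxy-4,6-bis(methoxymethoxy)-3-(3-methylbut-2-enyl)phenyl]propan-1-one | CCC(=O)c1c(OCOC)cc(OCOC)c(CC=C(C)C)c1O | intermediate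
5 | 1-[2-methoxy-4,6-bis(methoxymethoxy)-3-(3-methylbut-2-enyl)phenyl]propan-1-one | CCC(=O)c1c(OCOC)cc(OCOC)c(CC=C(C)C)c1OC | intermediate
6 | [(Z)-1-Ar-prop-1-enyloxy]trimethylsilane | C/C=C(\O[Si](C)(C)C)c1c(OCOC)cc(OCOC)c(CC=C(C)C)c1OC | intermediate
7 | 2-bromo-1-Ar-propan-1-one (racemic) | CC(Br)C(=O)c1c(OCOC)cc(OCOC)c(CC=C(C)C)c1OC | intermediate
8 | diethyl 3-oxopentanedioate | CCOC(=O)CC(=O)CC(=O)OCC | starting material
9 | diethyl 2-(1-Ar-1-oxopropan-2-yl)-3-oxopentanedioate (diastereomer mixture) | CCOC(=O)CC(=O)C(C(=O)OCC)C(C)C(=O)c1c(OCOC)cc(OCOC)c(CC=C(C)C)c1OC | intermediate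
10 | ethyl 5-Ar-2-(2-ethoxy-2-oxoethyl)-4-methylfuran-3-carboxylate | CCOC(=O)Cc1oc(-c2c(OCOC)cc(OCOC)c(CC=C(C)C)c2OC)c(C)c1C(=O)OCC | intermediate
11 | 2-[5-Ar-3-(hydroxymethyl)-4-methylfuran-2-yl]ethanol | OCCc1oc(-c2c(OCOC)cc(OCOC)c(CC=C(C)C)c2OC)c(C)c1CO | intermediate
12 | 5-Ar-2-(2-hydroxyethyl)-4-methylfuran-3-carbaldehyde | OCCc1oc(-c2c(OCOC)cc(OCOC)c(CC=C(C)C)c2OC)c(C)c1C=O | intermediate
13 | 2-(5-Ar-4-methyl-3-vinylfuran-2-yl)ethanol | OCCc1oc(-c2c(OCOC)cc(OCOC)c(CC=C(C)C)c2OC)c(C)c1C=C | intermediate
14 | 2-(5-Ar-4-methyl-3-vinylfuran-2-yl)acetaldehyde | O=CCc1oc(-c2c(OCOC)cc(OCOC)c(CC=C(C)C)c2OC)c(C)c1C=C | intermediate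
15 | 2-(5-Ar-4-methyl-3-vinylfuran-2-yl)acetic acid | OC(=O)Cc1oc(-c2c(OCOC)cc(OCOC)c(CC=C(C)C)c2OC)c(C)c1C=C | intermediate
16 | acetic 2-(5-Ar-4-methyl-3-vinylfuran-2-yl)acetic anhydride | CC(=O)OC(=O)Cc1oc(-c2c(OCOC)cc(OCOC)c(CC=C(C)C)c2OC)c(C)c1C=C | intermediate
17 | 2-(5-Ar-4-methyl-3-vinylfuran-2-yl)ethenone (furylketene) | O=C=Cc1oc(-c2c(OCOC)cc(OCOC)c(CC=C(C)C)c2OC)c(C)c1C=C | intermediate
18 | 2-Ar-3-methyl-5H-1-benzofuran-6-one | O=C1CC=C2C(C)=C(c3c(OCOC)cc(OCOC)c(CC=C(C)C)c3OC)OC2=C1 | intermediate
19 | 2-Ar-3-methyl-1-benzofuran-6-ol | Cc1c(-c2c(OCOC)cc(OCOC)c(CC=C(C)C)c2OC)oc2cc(O)ccc12 | intermediate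
20 | 2-Ar-3-methyl-1-benzofuran-6-yl acetate | CC(=O)Oc1ccc2c(C)c(-c3c(OCOC)cc(OCOC)c(CC=C(C)C)c3OC)oc2c1 | intermediate
21 | glycybenzofuran | COc1c(CC=C(C)C)c(O)cc(O)c1-c1oc2cc(O)ccc2c1C | target

## Step count

- Total step count: 13
- Longest linear sequence: 13 (1 → 21)

## Steps most likely to fail

**Step 11.** Ring closure may be outrun by intermolecular consumption of the ketene or the mixed anhydride (C-acetylation followed by decarboxylation, or dimerisation), or by thermal polymerisation of the vinylfuran.

The fallback closes ring A by metathesis. It sets out from 13 and comes back at 19.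
- Alcohol 13 is oxidised with Dess–Martin periodinane/NaHCO3 only as far as aldehyde 14, which is isolated this time.
- H2C=CHMgBr adds to give 1-(5-Ar-4-methyl-3-vinylfuran-2-yl)but-3-en-2-ol F1.
- A second Dess–Martin oxidation gives 1-(5-Ar-4-methyl-3-vinylfuran-2-yl)but-3-en-2-one F2.
- Ring-closing metathesis of the two terminal vinyl groups with the second-generation Grubbs catalyst, (H2IMes)(PCy3)Cl2Ru=CHPh, in dilute CH2Cl2 leaves the slow trisubstituted prenyl alkene alone and gives 2-Ar-3-methyl-7H-1-benzofuran-6-one F3.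
- F3 tautomerises to phenol 19, and the route resumes at step 13.

**Step 6.** Acid-induced loss of the acetal protecting groups, followed by addition of the freed 4-OH to the prenyl alkene, may compete with a dehydration that the shielded aryl ketone slows down.

The fallback builds the furan by a carbenoid [3+2] annulation and also spares the bromide and its alkylation. It sets out from 5 and 8 and comes back at 10.
- Ketone 5 is silylated as in step 4, and silyl enol ether 6 is isolated.
- Diazo transfer to 8 (4-acetamidobenzenesulfonyl azide, 1 equiv, Et3N, MeCN) gives diethyl 2-diazo-3-oxopentanedioate F4.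
- Rh2(OAc)4 (cat.) in CH2Cl2 decomposes F4 in the presence of 6. The electrophilic carbenoid attacks the electron-rich enol ether carbon in preference to the prenyl alkene, and the keto oxygen closes the ring.
- The product is ethyl 5-Ar-2-(2-ethoxy-2-oxoethyl)-4-methyl-5-(trimethylsilyloxy)-4,5-dihydrofuran-3-carboxylate F5.
- F5 loses silanol on silica gel or with catalytic PPTS at room temperature to give furan 10.

**Step 2.** Poor site selectivity between the two ortho hydroxyls in the second acetalisation would carry the methyl ether of step 3 to the wrong oxygen.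

The fallback fixes the pattern by symmetry and a Claisen rearrangement and replaces steps 1 and 2. It sets out from 1 and comes back at 4.
- Flopropione 1 with MOMCl (2.2 equiv)/i-Pr2NEt can give only one chelated bis-ether, 1-[2-hydroxy-4,6-bis(methoxymethoxy)phenyl]propan-1-one F6.
- O-alkylation with 3-chloro-3-methylbut-1-yne (DBU, CuCl2 cat., MeCN, 0 °C) gives 1-[2-(2-methylbut-3-yn-2-yloxy)-4,6-bis(methoxymethoxy)phenyl]propan-1-one F7.
- Semi-hydrogenation (H2, Pd/CaCO3 poisoned with Pb(OAc)2, quinoline) gives 1-[2-(2-methylbut-3-en-2-yloxy)-4,6-bis(methoxymethoxy)phenyl]propan-1-one F8.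
- An aromatic Claisen rearrangement in hot toluene can migrate only to C3, since C1 carries the acyl group. The allyl inversion turns the 1,1-dimethylallyl group into the prenyl group of 4.

## Further compounds

F1 | step 11 | 1-(5-Ar-4-methyl-3-vinylfuran-2-yl)but-3-en-2-ol (racemic) | C=CC(O)Cc1oc(-c2c(OCOC)cc(OCOC)c(CC=C(C)C)c2OC)c(C)c1C=C
F2 | step 11 | 1-(5-Ar-4-methyl-3-vinylfuran-2-yl)but-3-en-2-one | C=CC(=O)Cc1oc(-c2c(OCOC)cc(OCOC)c(CC=C(C)C)c2OC)c(C)c1C=C
F3 | step 11 | 2-Ar-3-methyl-7H-1-benzofuran-6-one | O=C1C=Cc2c(C)c(-c3c(OCOC)cc(OCOC)c(CC=C(C)C)c3OC)oc2C1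
F4 | step 6 | diethyl 2-diazo-3-oxopentanedioate | CCOC(=O)CC(=O)C(=[N+]=[N-])C(=O)OCC
F5 | step 6 | ethyl 5-Ar-2-(2-ethoxy-2-oxoethyl)-4-methyl-5-(trimethylsilyloxy)-4,5-dihydrofuran-3-carboxylate (diastereomer mixture) | CCOC(=O)CC1=C(C(=O)OCC)C(C)C(O[Si](C)(C)C)(c2c(OCOC)cc(OCOC)c(CC=C(C)C)c2OC)O1
F6 | step 2 | 1-[2-hydroxy-4,6-bis(methoxymethoxy)phenyl]propan-1-one | CCC(=O)c1c(O)cc(OCOC)cc1OCOC
F7 | step 2 | 1-[2-(2-methylbut-3-yn-2-yloxy)-4,6-bis(methoxymethoxy)phenyl]propan-1-one | CCC(=O)c1c(OC(C)(C)C#C)cc(OCOC)cc1OCOC
F8 | step 2 | 1-[2-(2-methylbut-3-en-2-yloxy)-4,6-bis(methoxymethoxy)phenyl]propan-1-one | CCC(=O)c1c(OC(C)(C)C=C)cc(OCOC)cc1OCOC
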